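The constants and the charge come first, for a catalyst that is being lost to spent catalyst while it works.

    spent carrier + salt in the second phase ⇌ fresh carrier + spent salt in the second phase (K1 = 0.093, k1 = 4.64 /M/min)
    substrate + fresh carrier → target + spent carrier (k2 = 457 /M/min)
    2 substrate → homo dimer (k3 = 1.10 × 10⁻⁴ /M/min)
    2 spent carrier → spent catalyst (k4 = 15.0 /M/min)

substrate 0.20 M; salt in the second phase 1.50 equiv; spent carrier 2.5 mol%; volume of the second phase over the first 0.50

- percent here means substrate units held: one homo dimer counts as two
- a step written with two of one species runs at k times the square of its concentration and takes two of it each time
- in the second phase: salt in the second phase, spent salt in the second phase; everything else is in the first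
- charges count per volume of the first phase; a concentration in a rate is the amount of a species over the volume of its own phase; every rate counts per litre of the first phase
- a form made of two catalysts counts as two
- charge of substrate (flask): 0.20 M

- the form that holds most of the catalyst when 5.0% of the substrate are converted (spent carrier / fresh carrier / spent catalyst)
- its share of the catalyst then
- apparent order in spent carrier when 5.0% of the substrate are converted (percent change of the rate of making target for one percent more spent carrier charged)

Counting the salt over its own phase, spent carrier turns to fresh carrier at 2.78 /min per spent carrier. Fresh carrier is consumed by substrate at 91.4 /min, much faster, so spent carrier is the resting state and

fresh over spent = 3.05%.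

Target is then made at g times spent carrier, 0.0139 M/min at the start. Taking the conversion as target, I need 0.0100 M, which without loss takes 0.718 min.

The quantity I carry is the catalyst's life, the time in which pairing, taken by itself, brings the charged spent carrier to half:

life = 1 / (2 × 15.0 /M/min × 0.00500 M) = 6.67 min

The fraction left after a time t is 1 / (1 + t/life), which is 90.3% at that first time. Replacing the falling curve by the mean of its two ends gives 95.1%, and the time stretches to 0.755 min.

That straight mean is the weak link, since the curve bends. Integrating it properly gives

target made = r × life × ln(1 + t/life),

so the time is 0.759 min, and the straight mean was off by 0.449%. The fraction left is 89.8%, and after the fresh carrier is set aside, spent carrier holds 87.1%. In this line r is proportional to the charge of spent carrier and life inversely proportional to it, so their product does not change with the charge, the fraction left at fixed conversion stays put and I commit to order one.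

The forecast says spent carrier, 87% and order 0.99, holding that “at fixed conversion the surviving fraction barely depends on the charge”.

This flask gives spent carrier at 87.1% and order 1.0, after 0.810 min, when spent catalyst holds 10.3% of the catalyst. Carried on to 20.0 min, the life puts spent carrier at 25.0% of its charge, and this flask shows 25.4%. A flask with twice the salt in the second phase keeps the same life but turns over at 5.56 /min per spent carrier, so the integrated line puts a factor of 0.487 on the time; that run gives 0.503.

All constants were drawn at random within sensible limits; what happens was integrated by code.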